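**Remark (abbreviations and assumptions):** prenyl = 3-methylbut-2-en-1-yl; MOM = methoxymethyl; TBS = tert-butyldimethylsilyl; TMS = trimethylsilyl; ArB = 2-methoxy-4-(methoxymethoxy)-3-prenylphenyl. The empirical face rule of the titanium–tartrate epoxidation is assumed to hold for the 2-arylallyl alcohol 7 as it does for other 2-substituted allyl alcohols. Diene 21 is assumed to be used without purification.

## Analysis of the target

Target 28 is a 3-hydroxyisoflavanone: a chroman-4-one (rings A and C) whose C3 carries a hydroxyl group and ring B, a 4-hydroxy-2-methoxy-3-prenylphenyl group. Ring A carries hydroxyl groups at C5 and C7 and a prenyl group between them at C6. C3 is the only stereocentre and has the R configuration. It is quaternary, oxygenated, benzylic and α to the C4 ketone, so it cannot epimerise by enolisation, but it also cannot be corrected once it is set. The sensitive groups are the two prenyl groups (each ortho to a phenol, so acid can close chromans, and oxidants or electrophilic halogen can attack the double bonds), the phenols, and the tertiary α-ketol. An alkoxide at the C2 oxygen of an open-chain precursor can also lose C2 by retro-aldol cleavage. Three things make the synthesis hard: the absolute configuration at a fully substituted carbinol carbon, the regiochemistry of ring A (prenyl at C6 and not C8, and which ring-A oxygen becomes O1), and one methyl ether among four oxygens on the arenes. The strategy rests on the C5(O)–C6(prenyl)–C7(O) triad beside C4a, which bears the C4 acyl carbon. C5, C6, C7 and C8 are a 2-prenylacetoacetate in disguise (C5 ester carbon, C6 α-carbon, C7 ketone carbon, C8 methyl), so ring A can be built from a dienol ether of that ester and an acetylenic ketone that supplies C8a and C4a and already carries C4, C3 and ring B.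

## Retrosynthetic reasoning

**28 ⇒ 27.** The last operation should make the fewest demands. The three phenols and the tertiary alcohol of 28 are covered as MOM acetals in 27 and released together by acid. Acetals survive base, fluoride and organometallic reagents, and on the tertiary oxygen an acetal cannot move to a neighbouring alkoxide as a silyl group would.

**27 ⇒ 26 ⇒ 25 ⇒ 24 (O1–C8a).** Ring C is opened at the aryl–oxygen bond. This leaves an aryl bromide and a primary alcohol in 26, and the bromine can be brought in on an acetylenic carbon, so the question of which ring-A oxygen becomes O1 never arises. A cut at O1–C2 would need a C8a phenol beside the C5 phenol and would bring back the task of telling two ortho oxygens apart. A cut at C2–C3 would put the stereocentre at stake. Forward, a copper-catalysed intramolecular O-arylation has to close a six-membered ring onto a bromide activated by the ortho carbonyl. 26 comes from 25 by removal of the primary silyl group, and 25 from diphenol 24 by acetal formation.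

**24 ⇒ 17 + 21 (C4a–C5 and C8–C8a).** Ring A is taken apart completely. The two bonds cut are those that a [4+2] cycloaddition of diene 21 with bromo-ynone 17 forms. This places the prenyl group between the two oxygens by construction, sets the bromine at C8a, and joins the ring-A and ring-B halves in one step. No electrophilic substitution on a finished phloroglucinol-type ring is needed, so the 6- versus 8-prenyl problem does not appear. The forward reaction has to add the diene across the triple bond with the CH2 terminus on the bromine-bearing carbon and then aromatise.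

**21 ⇒ 20 ⇒ 19 ⇒ 18 + 2.** The diene is the bis-silyl dienol ether of the prenylated acetoacetate 19, made by two successive enolisations and silylations. 19 comes from 18 and 2 by C-alkylation.

**17 ⇒ 16 ⇒ 15 ⇒ 14 (C4–alkyne bond).** The bromine is put on last, onto the terminal ynone 16. The ynone is disconnected between C4 and the alkyne, giving aldehyde 14 and a two-carbon acetylide, with an oxidation in between. The aldehyde has no α-hydrogen, so the stereocentre is safe.

**14 ⇒ 12 ⇒ 11 ⇒ 10 ⇒ 9.** The aldehyde carbon is traced to a CH2–S carbon through a Pummerer rearrangement of sulfoxide 12. The two hydroxyl groups of 9 differ in steric demand and are protected one after the other, silyl on the primary and acetal on the tertiary oxygen.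

**9 ⇒ 8 ⇒ 7 (C–S and C3–O).** The carbinol carbon of 9 carries two CH2 arms. They are told apart by making one of them the CH2 of an epoxide, which a sulfur nucleophile opens under basic conditions without touching the C–O bond at the stereocentre. Epoxy alcohol 8 comes from allyl alcohol 7 by hydroxyl-directed asymmetric epoxidation. This is preferred over an osmium-based dihydroxylation, which would not distinguish the styrene-type double bond from the prenyl double bond.

**7 ⇒ 6 ⇒ 5.** The hydroxymethyl group is attached by cross-coupling to enol triflate 6, which comes from methyl ketone 5.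

**5 ⇒ 4 ⇒ 3 ⇒ 1 + 2.** The two ring-B oxygens are differentiated through the hydrogen bond of the 2-OH to the acetyl group: acetal on the free 4-OH, then methyl on the chelated 2-OH. The prenyl group is placed at C3 of 1 by C-alkylation with 2.

## Alternatives that were turned down

**Alternative 1:** Both prenyl groups are disconnected from the finished core at C6 and C3′ and traced to the bis(tertiary allyl) ether A1. Heating A1 should trigger two aromatic Claisen rearrangements to give the diprenyl diol A2.
- For: each ether has one free ortho position (C6 beside O5, C3′ beside O2′), so regiochemistry is fixed by construction, as in the chosen route.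
- For, and stronger than the chosen route: no alkene has to be carried through oxidations, so reagents that attack trisubstituted alkenes could be used to set C3.
- Against: A1 presupposes the whole enantiopure 3-hydroxyisoflavanone core, so C3, ring C and the choice of O1 remain unsolved.
- Against: two tertiary allyl ethers must be made on the chelated, hindered 5-OH and on the 2′-OH, in the presence of the tertiary 3-OH.
- Against: thermolysis exposes the α-ketol to conditions under which an acyloin shift is possible, and the C6 dienone can shift on toward C8.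
- Against: the 2′-OH of A2 must then be methylated in the presence of the 5-OH and 3-OH.
- Comparison: the chosen route builds ring A with the prenyl group already in place and marks O1 by a bromine. It pays for this by carrying prenyl groups through the sequence.

**Alternative 2:** The C3–O and C4–O bonds are cut to give the (E)-2,3-diarylallyl alcohol A3. A titanium–tartrate–hydroperoxide epoxidation gives epoxy alcohol A4, which is then closed to ring C and adjusted to the ketone at C4.
- For, and stronger than the chosen route: it is convergent and shorter, since both arenes enter whole and the carbon skeleton is complete before the asymmetric step.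
- For: the epoxidation is hydroxyl-directed, so the prenyl groups are tolerated.
- Against: the alkene of A3 carries two ortho-substituted aryl groups cis to each other, one of them 2,6-dioxygenated, which is a hindered substrate.
- Against: C4 of A4 is benzylic to a 2,4,6-trioxygenated ring and should ionise under the Lewis acidic conditions; aryl migration from C3 would then destroy the stereocentre.
- Against: ring A has to be prepared as a prenylated aldehyde with three different oxygen protecting groups, which moves the 6- versus 8-prenyl problem and does not solve it.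
- Against: by the empirical face rule the 3R epoxide A4 calls for the D-(−) tartrate ester; the L-(+) ester would give the antipode.
- Comparison: the chosen route uses the same kind of epoxidation, but on a terminal 2-arylallyl alcohol. Only one epoxide carbon is benzylic, and the epoxide is opened at CH2 under basic conditions. Ring-A regiochemistry comes from the cycloaddition.

**Alternative 3:** The C2–C3 bond is cut to give the ortho-methoxybenzil A5. Near-UV irradiation should move a methoxy hydrogen to the oxygen of the carbonyl remote from ring A, and the biradical should couple to give the 3-hydroxychroman-4-one A6.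
- For, and far stronger than the chosen route in step economy: ring C, the C2–C3 bond and the tertiary alcohol form in one step from a simple diketone.
- Against: the biradical has no inherent facial bias, so A6 is racemic unless an external chiral environment binds the diketone, and that is not a dependable control element.
- Against: the nearer carbonyl can abstract the same hydrogen and lead to a benzofuran-3-ol.
- Against: excited carbonyls can react with the prenyl double bonds or abstract their benzylic–allylic hydrogens.
- Against: the 2′-silyl ether of A6 must later be exchanged for methyl beside other phenols.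
- Comparison: the chosen route sets C3 early by a reagent-controlled reaction of predictable sense and never exposes the prenyl groups to excited ketones. It needs many more steps.

Key step: step 18

## Route

**Step 1**
Reactants: 1 2,4-dihydroxyacetophenone; 2 prenyl bromide
Product: 3 1-(2,4-dihydroxy-3-prenylphenyl)ethanone
Conditions: KOH (aq., 10%), 0 °C → rt
Reagents that add atoms: none
Why: Phenoxide C-alkylation: in water the dianion of 1 should react with the allylic bromide mainly at C3, the carbon activated by both oxygens; the 5-prenyl isomer and O-prenyl ethers are removed by chromatography.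

**Step 2**
Reactants: 3 1-(2,4-dihydroxy-3-prenylphenyl)ethanone
Product: 4 1-[2-hydroxy-4-(methoxymethoxy)-3-prenylphenyl]ethanone
Conditions: MOMCl, iPr2NEt, CH2Cl2, 0 °C → rt
Reagents that add atoms: chloromethyl methyl ether, COCCl
Why: Williamson-type acetal formation; the 2-OH is locked in a hydrogen bond to the acetyl oxygen and flanked by the prenyl group, so only the 4-OH should react.

**Step 3**
Reactants: 4 1-[2-hydroxy-4-(methoxymethoxy)-3-prenylphenyl]ethanone
Product: 5 1-[2-methoxy-4-(methoxymethoxy)-3-prenylphenyl]ethanone (ArB–COCH3)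
Conditions: MeI, K2CO3, DMF, rt → 40 °C
Reagents that add atoms: iodomethane, CI
Why: Williamson ether synthesis on the remaining chelated phenol under more forcing conditions; acetal and alkene are inert to base.

**Step 4**
Reactants: 5 ArB–COCH3
Product: 6 1-ArB-vinyl trifluoromethanesulfonate
Conditions: KN(SiMe3)2, THF, −78 °C; PhNTf2, −78 → 0 °C
Reagents that add atoms: N-phenylbis(trifluoromethanesulfonimide), O=S(=O)(N(c1ccccc1)S(=O)(=O)C(F)(F)F)C(F)(F)F
Why: Kinetic enolisation of the methyl ketone and O-sulfonylation give the 1-arylvinyl triflate; no other acidic site competes at −78 °C.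

**Step 5**
Reactants: 6 1-ArB-vinyl trifluoromethanesulfonate
Product: 7 2-ArB-prop-2-en-1-ol
Conditions: Bu3SnCH2OH, Pd(PPh3)4 (cat.), LiCl, 1,4-dioxane, 90 °C
Reagents that add atoms: (tributylstannyl)methanol, CCCC[Sn](CCCC)(CCCC)CO
Why: Stille cross-coupling of an enol triflate with a hydroxymethylstannane, with chloride assisting the zerovalent palladium cycle; it installs the CH2OH arm directly at the allylic alcohol oxidation level.

**Step 6**
Reactants: 7 2-ArB-prop-2-en-1-ol
Product: 8 [(2R)-2-ArB-oxiran-2-yl]methanol
Conditions: Ti(OiPr)4 (cat.), D-(−)-diisopropyl tartrate (cat.), t-BuOOH, 4 Å molecular sieves, CH2Cl2, −25 °C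
Reagents that add atoms: tert-butyl hydroperoxide, CC(C)(C)OO
Why: Sharpless asymmetric epoxidation: titanium binds the allylic hydroxyl, so only this alkene is oxidised and the prenyl group is left alone. By the empirical face rule the D-(−) tartrate should deliver oxygen to the face that makes the new quaternary centre R. Catalytic titanium, sieves and low temperature limit opening of the benzylic epoxide, which is used crude after a non-acidic work-up.

**Step 7**
Reactants: 8 [(2R)-2-ArB-oxiran-2-yl]methanol
Product: 9 (2R)-2-ArB-3-(phenylsulfanyl)propane-1,2-diol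
Conditions: PhSH, NaOH (aq., 0.5 M), t-BuOH, 65 °C
Reagents that add atoms: thiophenol, Sc1ccccc1
Why: The thiolate opens the 2,2-disubstituted epoxide by SN2 attack at CH2, so the C–O bond at the stereocentre is untouched. Base-induced epoxide migration (Payne rearrangement) is degenerate here and returns the same enantiomer. Sulfur marks the arm that becomes C4.

**Step 8**
Reactants: 9 (2R)-2-ArB-3-(phenylsulfanyl)propane-1,2-diol
Product: 10 (2R)-2-ArB-1-(tert-butyldimethylsilyloxy)-3-(phenylsulfanyl)propan-2-ol
Conditions: TBSCl, imidazole, DMF, 0 °C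
Reagents that add atoms: tert-butyldimethylsilyl chloride, CC(C)(C)[Si](C)(C)Cl
Why: Silylation discriminates the primary hydroxyl from the hindered tertiary one.

**Step 9**
Reactants: 10 (2R)-2-ArB-1-(tert-butyldimethylsilyloxy)-3-(phenylsulfanyl)propan-2-ol
Product: 11 tert-butyl{[(2R)-2-ArB-2-(methoxymethoxy)-3-(phenylsulfanyl)propyl]oxy}dimethylsilane
Conditions: MOMCl, iPr2NEt, n-Bu4NI (cat.), ClCH2CH2Cl, 60 °C
Reagents that add atoms: chloromethyl methyl ether, COCCl
Why: Alkylation of the tertiary alcohol by the iodomethyl ether formed in situ (Finkelstein activation). An amine base is used so that no alkoxide forms that could pull the silyl group across; the acetal itself cannot migrate under base later.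

**Step 10**
Reactants: 11 tert-butyl{[(2R)-2-ArB-2-(methoxymethoxy)-3-(phenylsulfanyl)propyl]oxy}dimethylsilane
Product: 12 tert-butyl{[(2R)-2-ArB-2-(methoxymethoxy)-3-(phenylsulfinyl)propyl]oxy}dimethylsilane (both configurations at sulfur)
Conditions: NaIO4, MeOH/THF/H2O, 0 °C → rt
Reagents that add atoms: sodium periodate, [Na+].[O-]I(=O)(=O)=O
Why: Periodate oxidises the sulfide to the sulfoxide and stops there; alkenes and arenes are not attacked, and the sulfur epimers converge in step 11.

**Step 11**
Reactants: 12 tert-butyl{[(2R)-2-ArB-2-(methoxymethoxy)-3-(phenylsulfinyl)propyl]oxy}dimethylsilane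
Product: 14 (2R)-2-ArB-3-(tert-butyldimethylsilyloxy)-2-(methoxymethoxy)propanal, via α-trifluoroacetoxy sulfide 13 (not isolated)
Conditions: (CF3CO)2O, 2,6-lutidine, MeCN, 0 °C; then aq. NaHCO3, rt
Reagents that add atoms: trifluoroacetic anhydride, O=C(OC(=O)C(F)(F)F)C(F)(F)F
Why: Pummerer rearrangement: O-acylation, loss of trifluoroacetate to a thionium ion, capture at carbon, and mild hydrolysis of the O,S-acetal release the aldehyde. The neighbouring carbon is quaternary, so neither elimination nor epimerisation is possible.

**Step 12**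
Reactants: 14 (2R)-2-ArB-3-(tert-butyldimethylsilyloxy)-2-(methoxymethoxy)propanal
Product: 15 (4R)-4-ArB-5-(tert-butyldimethylsilyloxy)-4-(methoxymethoxy)pent-1-yn-3-ol (both C3 epimers)
Conditions: HC≡CMgBr, THF, −78 → 0 °C; aq. NH4Cl
Reagents that add atoms: ethynylmagnesium bromide, C#C[Mg]Br
Why: Grignard addition to the non-enolisable aldehyde; the carbinol configuration is irrelevant because it is oxidised in step 13.

**Step 13**
Reactants: 15 (4R)-4-ArB-5-(tert-butyldimethylsilyloxy)-4-(methoxymethoxy)pent-1-yn-3-ol
Product: 16 (4R)-4-ArB-5-(tert-butyldimethylsilyloxy)-4-(methoxymethoxy)pent-1-yn-3-one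
Conditions: Dess–Martin periodinane, NaHCO3, CH2Cl2, 0 °C → rt
Reagents that add atoms: none
Why: Dess–Martin oxidation of the propargylic alcohol under buffered conditions; silyl ether, acetals and alkene are inert.

**Step 14**
Reactants: 16 (4R)-4-ArB-5-(tert-butyldimethylsilyloxy)-4-(methoxymethoxy)pent-1-yn-3-one
Product: 17 (4R)-1-bromo-4-ArB-5-(tert-butyldimethylsilyloxy)-4-(methoxymethoxy)pent-1-yn-3-one
Conditions: NBS, AgNO3 (cat.), acetone, rt, dark
Reagents that add atoms: N-bromosuccinimide, O=C1CCC(=O)N1Br
Why: Silver-catalysed electrophilic bromination of the terminal alkyne via the silver acetylide; with one equivalent of reagent this should be much faster than attack on the prenyl double bond or on ring B.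

**Step 15**
Reactants: 18 methyl acetoacetate; 2 prenyl bromide
Product: 19 methyl 2-acetyl-5-methylhex-4-enoate
Conditions: NaH, THF, 0 °C; then 2, 0 °C → rt
Reagents that add atoms: none
Why: C-Alkylation of the sodium enolate with the allylic bromide (SN2); a small excess of 18 suppresses dialkylation.

**Step 16**
Reactants: 19 methyl 2-acetyl-5-methylhex-4-enoate
Product: 20 methyl 5-methyl-2-[1-(trimethylsilyloxy)ethylidene]hex-4-enoate
Conditions: Me3SiCl, Et3N, pentane, rt
Reagents that add atoms: chlorotrimethylsilane, C[Si](C)(C)Cl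
Why: O-Silylation of the enolised ketone gives the silyl enol ether that activates the γ-methyl group.

**Step 17**
Reactants: 20 methyl 5-methyl-2-[1-(trimethylsilyloxy)ethylidene]hex-4-enoate
Product: 21 1-methoxy-2-prenyl-1,3-bis(trimethylsilyloxy)buta-1,3-diene
Conditions: LiN(iPr)2, THF, −78 °C; Me3SiCl, −78 °C → rt
Reagents that add atoms: chlorotrimethylsilane, C[Si](C)(C)Cl
Why: γ-Deprotonation of the vinylogous ester and O-silylation of the ester dienolate give the 1-alkoxy-1,3-bis(silyloxy)diene, which is moisture-sensitive and used without chromatography.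

**Step 18 (key step)**
Reactants: 17 (4R)-1-bromo-4-ArB-5-(tert-butyldimethylsilyloxy)-4-(methoxymethoxy)pent-1-yn-3-one; 21 1-methoxy-2-prenyl-1,3-bis(trimethylsilyloxy)buta-1,3-diene
Product: 24 (2R)-1-(2-bromo-4,6-dihydroxy-5-prenylphenyl)-2-ArB-3-(tert-butyldimethylsilyloxy)-2-(methoxymethoxy)propan-1-one, via cyclohexadiene cycloadduct 22 (not isolated), via 4-O-trimethylsilyl aryl ether 23 (not isolated)
Conditions: PhMe, −20 → 50 °C; then HCl (aq., 0.1 M), THF, 0 °C
Reagents that add atoms: none
Why: Diels–Alder cycloaddition with aromatisation, the benzannulation type established for 1-alkoxy-1,3-bis(silyloxy)butadienes with acetylenic ketones and 3-bromopropiolates. The diene is most nucleophilic at its CH2 terminus and the ynone most electrophilic at the bromine-bearing β-carbon, so C8–C8a should form first (asynchronous, or stepwise through a silyl-stabilised zwitterion) and the ketene acetal carbon then bonds to the α-carbon (C5–C4a). Ring A therefore closes by an intermolecular [4+2] union of two components, not by cyclisation of a tethered chain. Adduct 22 aromatises by 1,4-elimination of the methoxy group together with the adjacent silyl group, followed by tautomerisation to 23; dilute acid removes the remaining aryl silyl ether. The regiochemistry needed (bromine at C8a, prenyl between the two oxygens) follows from this polarity match and from the position of the prenyl group on C2 of the diene, not from any directing effect in a finished arene. No stereocentre is created, and the existing one is quaternary without an α-hydrogen, so it is not at risk. The step also needs chemoselectivity: the diene must add across the triple bond and not displace bromide or attack the hindered ketone, which a low starting temperature and the absence of Lewis acid should favour.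

**Step 19**
Reactants: 24 (2R)-1-(2-bromo-4,6-dihydroxy-5-prenylphenyl)-2-ArB-3-(tert-butyldimethylsilyloxy)-2-(methoxymethoxy)propan-1-one
Product: 25 (2R)-1-[2-bromo-4,6-bis(methoxymethoxy)-5-prenylphenyl]-2-ArB-3-(tert-butyldimethylsilyloxy)-2-(methoxymethoxy)propan-1-one
Conditions: NaH, MOMCl, DMF, 0 °C → rt
Reagents that add atoms: chloromethyl methyl ether, COCCl
Why: Williamson-type protection of both phenols, including the chelated one, through the sodium phenoxides; free phenoxides would interfere with the copper-catalysed coupling. No aliphatic hydroxyl is free at this stage.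

**Step 20**
Reactants: 25 (2R)-1-[2-bromo-4,6-bis(methoxymethoxy)-5-prenylphenyl]-2-ArB-3-(tert-butyldimethylsilyloxy)-2-(methoxymethoxy)propan-1-one
Product: 26 (2R)-1-[2-bromo-4,6-bis(methoxymethoxy)-5-prenylphenyl]-2-ArB-3-hydroxy-2-(methoxymethoxy)propan-1-one
Conditions: HF·pyridine, pyridine, THF, 0 °C → rt
Reagents that add atoms: none
Why: Fluoride cleaves the primary silyl ether; the buffered reagent avoids the basic alkoxide that unbuffered fluoride would generate β to the ketone. Acetals and aryl bromide are inert.

**Step 21**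
Reactants: 26 (2R)-1-[2-bromo-4,6-bis(methoxymethoxy)-5-prenylphenyl]-2-ArB-3-hydroxy-2-(methoxymethoxy)propan-1-one
Product: 27 (3R)-3-ArB-3,5,7-tris(methoxymethoxy)-6-prenylchroman-4-one
Conditions: CuI (cat.), 1,10-phenanthroline, Cs2CO3, PhMe, 90 °C
Reagents that add atoms: none
Why: Intramolecular Ullmann-type O-arylation: the monovalent copper–phenanthroline complex activates the C8a–Br bond, which is ortho to the carbonyl, and the primary alkoxide closes the six-membered ring C by forming O1–C8a. The tertiary oxygen is blocked by a non-migrating acetal, so only the primary oxygen can cyclise.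

**Step 22**
Reactants: 27 (3R)-3-ArB-3,5,7-tris(methoxymethoxy)-6-prenylchroman-4-one
Product: 28 (3R)-3,5,7-trihydroxy-3-(4-hydroxy-2-methoxy-3-prenylphenyl)-6-prenylchroman-4-one (target)
Conditions: HCl (aq., 3 M), MeOH, 45 °C
Reagents that add atoms: none
Why: Acid-catalysed transacetalisation to the solvent removes the three aryl MOM groups and the tertiary one; the temperature is kept moderate so that the prenyl groups do not add to the liberated ortho phenols. C3 is not at risk because a benzylic cation there is disfavoured by the adjacent carbonyl.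

## Compound list

1 | 2,4-dihydroxyacetophenone | CC(=O)c1ccc(O)cc1O | starting material
2 | prenyl bromide (1-bromo-3-methylbut-2-ene) | CC(C)=CCBr | starting material
3 | 1-(2,4-dihydroxy-3-prenylphenyl)ethanone | CC(=O)c1ccc(O)c(CC=C(C)C)c1O | intermediate
4 | 1-[2-hydroxy-4-(methoxymethoxy)-3-prenylphenyl]ethanone | CC(=O)c1ccc(OCOC)c(CC=C(C)C)c1O | intermediate
5 | 1-[2-methoxy-4-(methoxymethoxy)-3-prenylphenyl]ethanone | CC(=O)c1ccc(OCOC)c(CC=C(C)C)c1OC | intermediate
6 | 1-ArB-vinyl trifluoromethanesulfonate | C=C(OS(=O)(=O)C(F)(F)F)c1ccc(OCOC)c(CC=C(C)C)c1OC | intermediate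
7 | 2-ArB-prop-2-en-1-ol | C=C(CO)c1ccc(OCOC)c(CC=C(C)C)c1OC | intermediate
8 | [(2R)-2-ArB-oxiran-2-yl]methanol | C1[C@](O1)(CO)c2ccc(OCOC)c(CC=C(C)C)c2OC | intermediate
9 | (2R)-2-ArB-3-(phenylsulfanyl)propane-1,2-diol | C(Sc1ccccc1)[C@](O)(CO)c1ccc(OCOC)c(CC=C(C)C)c1OC | intermediate
10 | (2R)-2-ArB-1-(tert-butyldimethylsilyloxy)-3-(phenylsulfanyl)propan-2-ol | C(Sc1ccccc1)[C@](O)(CO[Si](C)(C)C(C)(C)C)c1ccc(OCOC)c(CC=C(C)C)c1OC | intermediate
11 | tert-butyl{[(2R)-2-ArB-2-(methoxymethoxy)-3-(phenylsulfanyl)propyl]oxy}dimethylsilane | C(Sc1ccccc1)[C@](OCOC)(CO[Si](C)(C)C(C)(C)C)c1ccc(OCOC)c(CC=C(C)C)c1OC | intermediate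
12 | tert-butyl{[(2R)-2-ArB-2-(methoxymethoxy)-3-(phenylsulfinyl)propyl]oxy}dimethylsilane, both sulfur epimers | C(S(=O)c1ccccc1)[C@](OCOC)(CO[Si](C)(C)C(C)(C)C)c1ccc(OCOC)c(CC=C(C)C)c1OC | intermediate
13 | (2R)-2-ArB-3-(tert-butyldimethylsilyloxy)-2-(methoxymethoxy)-1-(phenylsulfanyl)propyl trifluoroacetate, both C1 epimers | C(Sc1ccccc1)(OC(=O)C(F)(F)F)[C@](OCOC)(CO[Si](C)(C)C(C)(C)C)c1ccc(OCOC)c(CC=C(C)C)c1OC | intermediate (not isolated)
14 | (2R)-2-ArB-3-(tert-butyldimethylsilyloxy)-2-(methoxymethoxy)propanal | O=C[C@](OCOC)(CO[Si](C)(C)C(C)(C)C)c1ccc(OCOC)c(CC=C(C)C)c1OC | intermediate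
15 | (4R)-4-ArB-5-(tert-butyldimethylsilyloxy)-4-(methoxymethoxy)pent-1-yn-3-ol, both C3 epimers | C#CC(O)[C@](OCOC)(CO[Si](C)(C)C(C)(C)C)c1ccc(OCOC)c(CC=C(C)C)c1OC | intermediate
16 | (4R)-4-ArB-5-(tert-butyldimethylsilyloxy)-4-(methoxymethoxy)pent-1-yn-3-one | C#CC(=O)[C@](OCOC)(CO[Si](C)(C)C(C)(C)C)c1ccc(OCOC)c(CC=C(C)C)c1OC | intermediate
17 | (4R)-1-bromo-4-ArB-5-(tert-butyldimethylsilyloxy)-4-(methoxymethoxy)pent-1-yn-3-one | BrC#CC(=O)[C@](OCOC)(CO[Si](C)(C)C(C)(C)C)c1ccc(OCOC)c(CC=C(C)C)c1OC | intermediate
18 | methyl acetoacetate | COC(=O)CC(C)=O | starting material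
19 | methyl 2-acetyl-5-methylhex-4-enoate | COC(=O)C(CC=C(C)C)C(C)=O | intermediate
20 | methyl 5-methyl-2-[1-(trimethylsilyloxy)ethylidene]hex-4-enoate | COC(=O)C(CC=C(C)C)=C(C)O[Si](C)(C)C | intermediate
21 | 1-methoxy-2-prenyl-1,3-bis(trimethylsilyloxy)buta-1,3-diene | COC(O[Si](C)(C)C)=C(CC=C(C)C)C(=C)O[Si](C)(C)C | intermediate
22 | (2R)-1-[2-bromo-6-methoxy-5-prenyl-4,6-bis(trimethylsilyloxy)cyclohexa-1,4-dien-1-yl]-2-ArB-3-(tert-butyldimethylsilyloxy)-2-(methoxymethoxy)propan-1-one | COC1(O[Si](C)(C)C)C(CC=C(C)C)=C(O[Si](C)(C)C)CC(Br)=C1C(=O)[C@](OCOC)(CO[Si](C)(C)C(C)(C)C)c1ccc(OCOC)c(CC=C(C)C)c1OC | intermediate (not isolated)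
23 | (2R)-1-[2-bromo-6-hydroxy-5-prenyl-4-(trimethylsilyloxy)phenyl]-2-ArB-3-(tert-butyldimethylsilyloxy)-2-(methoxymethoxy)propan-1-one | Brc1cc(O[Si](C)(C)C)c(CC=C(C)C)c(O)c1C(=O)[C@](OCOC)(CO[Si](C)(C)C(C)(C)C)c1ccc(OCOC)c(CC=C(C)C)c1OC | intermediate (not isolated)
24 | (2R)-1-(2-bromo-4,6-dihydroxy-5-prenylphenyl)-2-ArB-3-(tert-butyldimethylsilyloxy)-2-(methoxymethoxy)propan-1-one | Brc1cc(O)c(CC=C(C)C)c(O)c1C(=O)[C@](OCOC)(CO[Si](C)(C)C(C)(C)C)c1ccc(OCOC)c(CC=C(C)C)c1OC | intermediate
25 | (2R)-1-[2-bromo-4,6-bis(methoxymethoxy)-5-prenylphenyl]-2-ArB-3-(tert-butyldimethylsilyloxy)-2-(methoxymethoxy)propan-1-one | Brc1cc(OCOC)c(CC=C(C)C)c(OCOC)c1C(=O)[C@](OCOC)(CO[Si](C)(C)C(C)(C)C)c1ccc(OCOC)c(CC=C(C)C)c1OC | intermediate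
26 | (2R)-1-[2-bromo-4,6-bis(methoxymethoxy)-5-prenylphenyl]-2-ArB-3-hydroxy-2-(methoxymethoxy)propan-1-one | Brc1cc(OCOC)c(CC=C(C)C)c(OCOC)c1C(=O)[C@](OCOC)(CO)c1ccc(OCOC)c(CC=C(C)C)c1OC | intermediate
27 | (3R)-3-ArB-3,5,7-tris(methoxymethoxy)-6-prenylchroman-4-one | COc1c([C@@]2(OCOC)COc3cc(OCOC)c(CC=C(C)C)c(OCOC)c3C2=O)ccc(OCOC)c1CC=C(C)C | intermediate
28 | (3R)-3,5,7-trihydroxy-3-(4-hydroxy-2-methoxy-3-prenylphenyl)-6-prenylchroman-4-one | COc1c([C@@]2(O)COc3cc(O)c(CC=C(C)C)c(O)c3C2=O)ccc(O)c1CC=C(C)C | target

## Step count and least certain steps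

Total: 22 steps. Longest linear sequence: 19 steps (steps 1–14 and 18–22); the diene branch (steps 15–17) joins at step 18.

**Step 18 (key step).** The diene terminus may add to the bromoalkyne and then lose bromide or transfer silicon without closing the ring, because both new bonds form next to fully substituted carbons and the cycloaddition may be slow; adventitious acid can also desilylate the diene first. Fallback, setting out from diene 21 and aldehyde 14 and returning at 25: the same cycloaddition is run on the small dienophile methyl 3-bromopropiolate F1 (from methyl propiolate, NBS and catalytic AgNO3), the substrate class on which this benzannulation is established, to give methyl 2-bromo-4,6-dihydroxy-5-prenylbenzoate F2. Both phenols are protected (NaH, MOMCl) to give the bis-MOM ester F3, which is saponified (KOH, MeOH/H2O, reflux) to 2-bromo-4,6-bis(methoxymethoxy)-5-prenylbenzoic acid F4 and protodecarboxylated (Ag2CO3 cat., AcOH, DMSO, 120 °C) to the symmetric 1-bromo-3,5-bis(methoxymethoxy)-4-prenylbenzene F5. LiN(iPr)2 at −78 °C removes one of the two equivalent hydrogens between bromine and an acetal oxygen, and the aryllithium adds to aldehyde 14 to give the benzylic carbinol F6, which Dess–Martin oxidation converts into 25. The prenyl position is still fixed by construction; the C4–C4a bond is then made by carbonyl addition and no longer sits in the dienophile.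

**Step 6.** The tertiary benzylic C–O bond of epoxide 8 is assisted by the para-alkoxy group and may ionise under the Lewis acidic titanium conditions, giving ring-opened or rearranged material and lowering the enantiomeric purity. Fallback, setting out from 3 and returning at 9: the 4-OH is acylated (pivaloyl chloride, Et3N) to 4-acetyl-3-hydroxy-2-prenylphenyl pivalate F7, so that the para oxygen is a poor donor during the epoxidation. Methylation (MeI, K2CO3) gives 4-acetyl-3-methoxy-2-prenylphenyl pivalate F8, triflation as in step 4 gives the enol triflate F9, and the Stille hydroxymethylation of step 5 gives the allyl alcohol F10. The epoxidation of step 6 with the D-(−) tartrate then gives the (R)-epoxy alcohol pivalate F11. Thiophenol and aqueous NaOH open the epoxide and cleave the pivalate in the same flask to give the phenol (R)-4-[1,2-dihydroxy-3-(phenylsulfanyl)propan-2-yl]-3-methoxy-2-prenylphenol F12. MOMCl with K2CO3 in acetone protects only the phenol and gives 9.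

**Step 21.** The primary alkoxide of 26 may undergo retro-aldol cleavage (loss of the C2 carbon) faster than O-arylation, because the carbanion left behind is stabilised by the ketone and by ring B; reduction of the C–Br bond is a second possibility. Fallback, setting out from 25 and returning at 27, which never generates an alkoxide: Miyaura borylation (PdCl2(dppf) cat., bis(pinacolato)diboron, KOAc, 1,4-dioxane, 85 °C) gives the aryl pinacol boronate F13, and NaBO3·4H2O in THF/H2O oxidises it to the C8a phenol F14. HF·pyridine removes the silyl group to give the phenol alcohol F15, and a Mitsunobu reaction (PPh3, diisopropyl azodicarboxylate, THF, 0 °C) closes ring C by forming O1–C2 in place of O1–C8a.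

**Step 22.** While the tertiary MOM ether, which is deactivated by the neighbouring ketone, is still being cleaved, the liberated ortho phenols or the solvent may add across the prenyl double bonds (chroman formation). Fallback, setting out from 27 and returning at 28, in two orthogonal stages: a short exposure to dilute HCl in MeOH at room temperature removes only the three aryl acetals and gives the 3-O-methoxymethyl ether of the target F16; the remaining tertiary acetal is then cleaved under aprotic Lewis acid–thiol conditions (ZnBr2, n-PrSH, CH2Cl2, 0 °C).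

**Step 1.** The ambident phenoxide may be alkylated on oxygen, at C5, or twice, so the C3-prenyl ketone may be a minor component. Fallback, setting out from 1 and returning at 3: the unchelated 4-OH is alkylated with 3-chloro-3-methylbut-1-yne (K2CO3, KI, acetone) to give 1-[2-hydroxy-4-(2-methylbut-3-yn-2-yloxy)phenyl]ethanone F17. Semi-hydrogenation (H2, Pd/CaCO3 poisoned with Pb(OAc)2, quinoline) gives 1-[2-hydroxy-4-(2-methylbut-3-en-2-yloxy)phenyl]ethanone F18. Heating in N,N-diethylaniline at 130 °C effects an aromatic Claisen rearrangement, which the bond fixation of the chelated ketone should direct to C3, giving 3.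

## Further compounds

F1 | step 18 | methyl 3-bromoprop-2-ynoate | COC(=O)C#CBr
F2 | step 18 | methyl 2-bromo-4,6-dihydroxy-5-prenylbenzoate | COC(=O)c1c(Br)cc(O)c(CC=C(C)C)c1O
F3 | step 18 | methyl 2-bromo-4,6-bis(methoxymethoxy)-5-prenylbenzoate | COC(=O)c1c(Br)cc(OCOC)c(CC=C(C)C)c1OCOC
F4 | step 18 | 2-bromo-4,6-bis(methoxymethoxy)-5-prenylbenzoic acid | OC(=O)c1c(Br)cc(OCOC)c(CC=C(C)C)c1OCOC
F5 | step 18 | 1-bromo-3,5-bis(methoxymethoxy)-4-prenylbenzene | Brc1cc(OCOC)c(CC=C(C)C)c(OCOC)c1
F6 | step 18 | (2R)-1-[2-bromo-4,6-bis(methoxymethoxy)-5-prenylphenyl]-2-ArB-3-(tert-butyldimethylsilyloxy)-2-(methoxymethoxy)propan-1-ol, both C1 epimers | Brc1cc(OCOC)c(CC=C(C)C)c(OCOC)c1C(O)[C@](OCOC)(CO[Si](C)(C)C(C)(C)C)c1ccc(OCOC)c(CC=C(C)C)c1OC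
F7 | step 6 | 4-acetyl-3-hydroxy-2-prenylphenyl pivalate | CC(=O)c1ccc(OC(=O)C(C)(C)C)c(CC=C(C)C)c1O
F8 | step 6 | 4-acetyl-3-methoxy-2-prenylphenyl pivalate | CC(=O)c1ccc(OC(=O)C(C)(C)C)c(CC=C(C)C)c1OC
F9 | step 6 | 3-methoxy-2-prenyl-4-[1-(trifluoromethanesulfonyloxy)vinyl]phenyl pivalate | C=C(OS(=O)(=O)C(F)(F)F)c1ccc(OC(=O)C(C)(C)C)c(CC=C(C)C)c1OC
F10 | step 6 | 4-(3-hydroxyprop-1-en-2-yl)-3-methoxy-2-prenylphenyl pivalate | C=C(CO)c1ccc(OC(=O)C(C)(C)C)c(CC=C(C)C)c1OC
F11 | step 6 | 4-[(2R)-2-(hydroxymethyl)oxiran-2-yl]-3-methoxy-2-prenylphenyl pivalate | C1[C@](O1)(CO)c2ccc(OC(=O)C(C)(C)C)c(CC=C(C)C)c2OC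
F12 | step 6 | 4-[(2R)-1,2-dihydroxy-3-(phenylsulfanyl)propan-2-yl]-3-methoxy-2-prenylphenol | C(Sc1ccccc1)[C@](O)(CO)c1ccc(O)c(CC=C(C)C)c1OC
F13 | step 21 | (2R)-1-[4,6-bis(methoxymethoxy)-5-prenyl-2-(4,4,5,5-tetramethyl-1,3,2-dioxaborolan-2-yl)phenyl]-2-ArB-3-(tert-butyldimethylsilyloxy)-2-(methoxymethoxy)propan-1-one | CC1(C)OB(OC1(C)C)c2cc(OCOC)c(CC=C(C)C)c(OCOC)c2C(=O)[C@](OCOC)(CO[Si](C)(C)C(C)(C)C)c3ccc(OCOC)c(CC=C(C)C)c3OC
F14 | step 21 | (2R)-1-[2-hydroxy-4,6-bis(methoxymethoxy)-5-prenylphenyl]-2-ArB-3-(tert-butyldimethylsilyloxy)-2-(methoxymethoxy)propan-1-one | Oc1cc(OCOC)c(CC=C(C)C)c(OCOC)c1C(=O)[C@](OCOC)(CO[Si](C)(C)C(C)(C)C)c1ccc(OCOC)c(CC=C(C)C)c1OC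
F15 | step 21 | (2R)-3-hydroxy-1-[2-hydroxy-4,6-bis(methoxymethoxy)-5-prenylphenyl]-2-ArB-2-(methoxymethoxy)propan-1-one | Oc1cc(OCOC)c(CC=C(C)C)c(OCOC)c1C(=O)[C@](OCOC)(CO)c1ccc(OCOC)c(CC=C(C)C)c1OC
F16 | step 22 | (3R)-5,7-dihydroxy-3-(4-hydroxy-2-methoxy-3-prenylphenyl)-3-(methoxymethoxy)-6-prenylchroman-4-one | COc1c([C@@]2(OCOC)COc3cc(O)c(CC=C(C)C)c(O)c3C2=O)ccc(O)c1CC=C(C)C
F17 | step 1 | 1-[2-hydroxy-4-(2-methylbut-3-yn-2-yloxy)phenyl]ethanone | CC(=O)c1ccc(OC(C)(C)C#C)cc1O
F18 | step 1 | 1-[2-hydroxy-4-(2-methylbut-3-en-2-yloxy)phenyl]ethanone | CC(=O)c1ccc(OC(C)(C)C=C)cc1O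
A1 | alternative 1 | (3R)-3-hydroxy-7-(methoxymethoxy)-3-[4-(methoxymethoxy)-2-(2-methylbut-3-en-2-yloxy)phenyl]-5-(2-methylbut-3-en-2-yloxy)chroman-4-one | C=CC(C)(C)Oc1c([C@@]2(O)COc3cc(OCOC)cc(OC(C)(C)C=C)c3C2=O)ccc(OCOC)c1
A2 | alternative 1 | (3R)-3,5-dihydroxy-3-[2-hydroxy-4-(methoxymethoxy)-3-prenylphenyl]-7-(methoxymethoxy)-6-prenylchroman-4-one | Oc1c([C@@]2(O)COc3cc(OCOC)c(CC=C(C)C)c(O)c3C2=O)ccc(OCOC)c1CC=C(C)C
A3 | alternative 2 | (E)-3-[2-(tert-butyldimethylsilyloxy)-4,6-bis(methoxymethoxy)-5-prenylphenyl]-2-[2-methoxy-4-(methoxymethoxy)-3-prenylphenyl]prop-2-en-1-ol | OC/C(c1ccc(OCOC)c(CC=C(C)C)c1OC)=C/c1c(O[Si](C)(C)C(C)(C)C)cc(OCOC)c(CC=C(C)C)c1OCOC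
A4 | alternative 2 | [(2R,3R)-3-[2-(tert-butyldimethylsilyloxy)-4,6-bis(methoxymethoxy)-5-prenylphenyl]-2-[2-methoxy-4-(methoxymethoxy)-3-prenylphenyl]oxiran-2-yl]methanol | OC[C@@]1(c2ccc(OCOC)c(CC=C(C)C)c2OC)O[C@@H]1c1c(O[Si](C)(C)C(C)(C)C)cc(OCOC)c(CC=C(C)C)c1OCOC
A5 | alternative 3 | 1-[2-methoxy-4,6-bis(pivaloyloxy)-5-prenylphenyl]-2-[2-(tert-butyldimethylsilyloxy)-4-(pivaloyloxy)-3-prenylphenyl]ethane-1,2-dione | COc1cc(OC(=O)C(C)(C)C)c(CC=C(C)C)c(OC(=O)C(C)(C)C)c1C(=O)C(=O)c1ccc(OC(=O)C(C)(C)C)c(CC=C(C)C)c1O[Si](C)(C)C(C)(C)C
A6 | alternative 3 | (3R)-3-[2-(tert-butyldimethylsilyloxy)-4-(pivaloyloxy)-3-prenylphenyl]-3-hydroxy-5,7-bis(pivaloyloxy)-6-prenylchroman-4-one | CC(C)(C)[Si](C)(C)Oc1c([C@@]2(O)COc3cc(OC(=O)C(C)(C)C)c(CC=C(C)C)c(OC(=O)C(C)(C)C)c3C2=O)ccc(OC(=O)C(C)(C)C)c1CC=C(C)C
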